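C1 = ester-bearing CH, C2 = CH2, C3 = methyl-bearing alkene carbon, C4 = alkene CH, C5 = ketone carbon, C6 = methyl-bearing fusion carbon, C7/C8 = CH2, C9 = isopropyl carbinol carbon, C10 = fusion CH; ring A = seven-membered (C1–C6, C10), ring B = cyclopentane (C6–C10).
Feature used: the C1 and C9 oxygens flank C10 on the same face (cis-1,3), and C2 is the allylic CH2 of the C3-methyl enone, so C1–C2 is an allylation of a C1 aldehyde that the C9 oxygen can hold in a chelate.
Late disconnections: vanillate ester at C1–O; the C3=C4 enone from its exocyclic C3-methylene isomer; then C1–C2 by intramolecular Hosomi–Sakurai addition of a 2-(trimethylsilylmethyl)allyl ketone to the chelated C1 aldehyde.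
Precursor: C4–C5 by allylzinc addition to a C5 aldehyde, C9–isopropyl by organocerium addition, C10–C1 by formaldehyde aldol of the enolate formed in the asymmetric conjugate addition (C6–C5) of a silylmethyl Grignard reagent to 3-methylcyclopentenone.
Ring order: ring B is the starting enone; ring A is closed last, in the key step.

Key step: step 9

Remark on the chemistry: the copper–NHC catalyst is assumed to discriminate the enone faces with the silylmethyl Grignard reagent as it does with simple primary alkyl Grignard reagents; the ligand enantiomer that gives the 3S centre is used, and the configuration is to be secured at diol 8.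
Remark on the chemistry: a phenyldimethylsilyl group serves as the masked C5 hydroxyl. An alkoxysilane would be attacked by the C1 alkoxide of the formaldehyde trapping (six-membered siloxane), and the later oxidation would then free the C1 and C5 oxygens together.

Step 1
Reactants: 1 3-methylcyclopent-2-en-1-one; 2 (chloromethyl)dimethyl(phenyl)silane
Product: 5 (2S,3S)-3-{[dimethyl(phenyl)silyl]methyl}-2-(hydroxymethyl)-3-methylcyclopentan-1-one, via Grignard reagent 3 (not isolated), via magnesium enolate 4 (not isolated)
Conditions: 2, Mg, Et2O, reflux; then 1, Cu(OTf)2 (3 mol %), chiral N-mesityl-N'-(hydroxyalkyl)imidazolinium salt (NHC precursor, 4 mol %), Et2O, −30 °C; then CH2O gas (cracked paraformaldehyde), −78 → −30 °C; aq. NH4Cl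
Reagents that add atoms: formaldehyde, C=O
Why: Copper–NHC-catalysed asymmetric conjugate addition of a Grignard reagent to a β-substituted cyclic enone should set the quaternary C6 centre under catalyst control, and the regiodefined magnesium enolate should then undergo an aldol reaction with formaldehyde at C10 on the face anti to the bulky silylmethyl group, placing C1 trans to C5 (this is also the more stable epimer; any C10 epimer is to be removed by chromatography after step 2).

Step 2
Reactants: 5 (2S,3S)-3-{[dimethyl(phenyl)silyl]methyl}-2-(hydroxymethyl)-3-methylcyclopentan-1-one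
Product: 6 (2S,3S)-3-{[dimethyl(phenyl)silyl]methyl}-3-methyl-2-({[tri(propan-2-yl)silyl]oxy}methyl)cyclopentan-1-one
Conditions: TIPSCl, imidazole, DMF, 0 °C → rt
Reagents that add atoms: chlorotri(propan-2-yl)silane, CC(C)[Si](Cl)(C(C)C)C(C)C
Why: Imidazole-mediated silylation of the primary hydroxyl keeps the C1 oxygen distinguishable from the C5 oxygen released in step 4, blocks retro-aldol loss of formaldehyde, and gives an ether that withstands the acidic oxidation of step 4.

Step 3
Reactants: 6 (2S,3S)-3-{[dimethyl(phenyl)silyl]methyl}-3-methyl-2-({[tri(propan-2-yl)silyl]oxy}methyl)cyclopentan-1-one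
Product: 7 (1R,2S,3S)-3-{[dimethyl(phenyl)silyl]methyl}-3-methyl-1-(propan-2-yl)-2-({[tri(propan-2-yl)silyl]oxy}methyl)cyclopentan-1-ol
Conditions: iPrMgCl, CeCl3 (anhydrous), THF, −78 → 0 °C; aq. NH4Cl
Reagents that add atoms: isopropylmagnesium chloride, CC(C)[Mg]Cl
Why: Organocerium (Imamoto) 1,2-addition should suppress enolisation and β-hydride reduction of the hindered ketone, and the reagent should attack the cyclopentanone face anti to the adjacent C10 substituent, which sets C9 with its hydroxyl cis to C1.

Step 4
Reactants: 7 (1R,2S,3S)-3-{[dimethyl(phenyl)silyl]methyl}-3-methyl-1-(propan-2-yl)-2-({[tri(propan-2-yl)silyl]oxy}methyl)cyclopentan-1-ol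
Product: 8 (1R,2S,3S)-3-(hydroxymethyl)-3-methyl-1-(propan-2-yl)-2-({[tri(propan-2-yl)silyl]oxy}methyl)cyclopentan-1-ol
Conditions: KBr, AcOOH (in AcOH), NaOAc, AcOH, 0 °C → rt; aq. Na2S2O3
Reagents that add atoms: peracetic acid, CC(=O)OO
Why: One-pot Fleming–Tamao oxidation: bromine made in situ removes the phenyl group from silicon by ipso substitution and the peracid then turns the C5–Si bond into C5–OH, at a stage with no alkene or ketone and with a tertiary alcohol and a TIPS ether that tolerate buffered acetic acid.

Step 5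
Reactants: 8 (1R,2S,3S)-3-(hydroxymethyl)-3-methyl-1-(propan-2-yl)-2-({[tri(propan-2-yl)silyl]oxy}methyl)cyclopentan-1-ol
Product: 9 (1S,2S,3R)-3-hydroxy-1-methyl-3-(propan-2-yl)-2-({[tri(propan-2-yl)silyl]oxy}methyl)cyclopentane-1-carbaldehyde
Conditions: Dess–Martin periodinane, NaHCO3, CH2Cl2, 0 °C → rt
Reagents that add atoms: none
Why: Dess–Martin oxidation should take the neopentyl primary alcohol to the aldehyde while the tertiary alcohol is inert, and the aldehyde has no α-hydrogen, so C6 cannot epimerise.

Step 6
Reactants: 9 (1S,2S,3R)-3-hydroxy-1-methyl-3-(propan-2-yl)-2-({[tri(propan-2-yl)silyl]oxy}methyl)cyclopentane-1-carbaldehyde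
Product: 10 (1S,2S,3R)-3-hydroxy-2-(hydroxymethyl)-1-methyl-3-(propan-2-yl)cyclopentane-1-carbaldehyde
Conditions: Bu4NF, AcOH (1:1), THF, rt
Reagents that add atoms: none
Why: Buffered fluoride desilylation frees the C1 hydroxyl before the allylsilane is introduced, so that group never meets fluoride; the trans placement of C1 and C5 on ring B disfavours lactol formation.

Step 7
Reactants: 10 (1S,2S,3R)-3-hydroxy-2-(hydroxymethyl)-1-methyl-3-(propan-2-yl)cyclopentane-1-carbaldehyde; 11 2-(chloromethyl)-3-(trimethylsilyl)prop-1-ene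
Product: 13 1-[(1S,2S,3R)-3-hydroxy-2-(hydroxymethyl)-1-methyl-3-(propan-2-yl)cyclopentyl]-3-[(trimethylsilyl)methyl]but-3-en-1-ol (both epimers at the new C5 carbinol), via allylzinc chloride 12 (not isolated)
Conditions: 11, Zn dust, LiCl, THF, rt; then 10, −20 → 0 °C; aq. NH4Cl
Reagents that add atoms: none
Why: Zinc-mediated carbonyl allylation (zinc insertion into the allylic chloride, then addition to the hindered aldehyde) forms C4–C5; the two hydroxyls only consume extra reagent, both allyl termini give the same product, and the C5 configuration is irrelevant because step 8 oxidises it.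

Step 8
Reactants: 13 1-[(1S,2S,3R)-3-hydroxy-2-(hydroxymethyl)-1-methyl-3-(propan-2-yl)cyclopentyl]-3-[(trimethylsilyl)methyl]but-3-en-1-ol
Product: 14 (1R,2R,5S)-2-hydroxy-5-methyl-2-(propan-2-yl)-5-{3-[(trimethylsilyl)methyl]but-3-enoyl}cyclopentane-1-carbaldehyde
Conditions: Dess–Martin periodinane (excess), NaHCO3, CH2Cl2, 0 °C → rt; short neutral silica pad, used at once
Reagents that add atoms: none
Why: A buffered double Dess–Martin oxidation should convert the C1 primary alcohol into the aldehyde and the C5 secondary alcohol into the ketone without acid or base, so the β,γ-unsaturated ketone is not conjugated, the allylsilane is not protodesilylated, the trans-1,2 arrangement prevents lactol or lactone formation, and C10 keeps its more stable configuration.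

Step 9
Reactants: 14 (1R,2R,5S)-2-hydroxy-5-methyl-2-(propan-2-yl)-5-{3-[(trimethylsilyl)methyl]but-3-enoyl}cyclopentane-1-carbaldehyde
Product: 16 (1R,3aS,8R,8aS)-1,8-dihydroxy-3a-methyl-6-methylidene-1-(propan-2-yl)octahydroazulen-4(1H)-one, via aluminium alkoxide chelate 15 (not isolated)
Conditions: Me2AlCl (2.5 equiv), CH2Cl2, −78 → −30 °C; aq. KNaC4H4O6
Reagents that add atoms: none
Why: Me2AlCl converts the C9 hydroxyl into a chloro(methyl)aluminium alkoxide (methane lost) whose aluminium also binds the C1 aldehyde oxygen in a six-membered chelate, the second equivalent raising its Lewis acidity by chloride abstraction. The terminal alkene carbon of the 2-(trimethylsilylmethyl)allyl group (C2) then adds to C1 in SE2' fashion, and the C3 cation, stabilised by the β-silicon, loses Me3SiCl to leave the exocyclic C3 methylene; this is an intramolecular Hosomi–Sakurai allylation, closest to the known Lewis-acid cyclisations of 2-substituted allylsilanes onto aldehydes that give methylenecycloheptanols. Ring A closes as a seven-membered ring, 7-exo-trig at the C1 carbonyl, with the allylsilane double bond taken into the ring and re-formed outside it at C3. The one new stereocentre, C1, is controlled by the chelate: the aldehyde oxygen is held on the side of the C9 oxygen, antiperiplanar to C10–H, while the chain anchored at C6 can bring C2 in only from the side away from C9, so the C1 oxygen ends cis to the C9 oxygen as a 1,3-diaxial-like aluminium diolate (8R). The step needs attack on the aldehyde and not the ketone, and reaction at the alkene terminus of the allylsilane: the ketone sits in the tether (attack on it would need a four-membered ring) and is not chelated, and silicon directs the electrophile to the terminal carbon. C6, C9 and C10 are untouched, the formyl group at C10 being already in its more stable orientation (cis to hydroxyl and methyl, trans to isopropyl and acyl).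

Step 10
Reactants: 16 (1R,3aS,8R,8aS)-1,8-dihydroxy-3a-methyl-6-methylidene-1-(propan-2-yl)octahydroazulen-4(1H)-one
Product: 17 (1R,3aS,8R,8aS)-1,8-dihydroxy-3a,6-dimethyl-1-(propan-2-yl)-2,3,3a,7,8,8a-hexahydroazulen-4(1H)-one
Conditions: DBU, toluene, rt → 50 °C
Reagents that add atoms: none
Why: Base-mediated alkene isomerisation: DBU removes the doubly activated C4 proton and the dienolate is reprotonated at the exocyclic carbon, which should move the double bond into conjugation with the C5 ketone; it is done before acylation because the free C1 hydroxyl is a poor leaving group for vinylogous elimination.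

Step 11
Reactants: 18 vanillic acid
Product: 20 4-[(tert-butyldimethylsilyl)oxy]-3-methoxybenzoic acid, via bis-silylated vanillate 19 (not isolated)
Conditions: TBSCl, imidazole, DMF, rt; then AcOH/THF/H2O, rt
Reagents that add atoms: tert-butylchlorodimethylsilane, CC(C)(C)[Si](C)(C)Cl
Why: Exhaustive silylation followed by selective hydrolysis of the much more labile silyl ester should leave the phenol protected and the acid free.

Step 12
Reactants: 17 (1R,3aS,8R,8aS)-1,8-dihydroxy-3a,6-dimethyl-1-(propan-2-yl)-2,3,3a,7,8,8a-hexahydroazulen-4(1H)-one; 20 4-[(tert-butyldimethylsilyl)oxy]-3-methoxybenzoic acid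
Product: 21 (1R,3aS,8R,8aS)-1-hydroxy-3a,6-dimethyl-4-oxo-1-(propan-2-yl)-1,2,3,3a,4,7,8,8a-octahydroazulen-8-yl 4-[(tert-butyldimethylsilyl)oxy]-3-methoxybenzoate
Conditions: DCC, DMAP, CH2Cl2, 0 °C → rt
Reagents that add atoms: none
Why: Steglich esterification should acylate the secondary C1 hydroxyl with retention (the C1–O bond is not broken), the tertiary C9 hydroxyl being too hindered to react.

Step 13
Reactants: 21 (1R,3aS,8R,8aS)-1-hydroxy-3a,6-dimethyl-4-oxo-1-(propan-2-yl)-1,2,3,3a,4,7,8,8a-octahydroazulen-8-yl 4-[(tert-butyldimethylsilyl)oxy]-3-methoxybenzoate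
Product: 22 (1R,3aS,8R,8aS)-1-hydroxy-3a,6-dimethyl-4-oxo-1-(propan-2-yl)-1,2,3,3a,4,7,8,8a-octahydroazulen-8-yl 4-hydroxy-3-methoxybenzoate (CNP0136950.1)
Conditions: Bu4NF, AcOH (1:1), THF, 0 °C
Reagents that add atoms: none
Why: Acetic-acid-buffered fluoride desilylation should cleave the aryl silyl ether quickly without a basic medium that could cause vinylogous elimination of the C1 carboxylate or ester cleavage.

Compound list
1 | 3-methylcyclopent-2-en-1-one | CC1=CC(=O)CC1 | starting material
2 | (chloromethyl)dimethyl(phenyl)silane | C[Si](C)(CCl)c1ccccc1 | starting material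
3 | {[dimethyl(phenyl)silyl]methyl}magnesium chloride | C[Si](C)(C[Mg]Cl)c1ccccc1 | intermediate
4 | chloromagnesium (3S)-3-{[dimethyl(phenyl)silyl]methyl}-3-methylcyclopent-1-en-1-olate | C[Si](C)(c1ccccc1)C[C@@]1(C)CCC(O[Mg]Cl)=C1 | intermediate
5 | (2S,3S)-3-{[dimethyl(phenyl)silyl]methyl}-2-(hydroxymethyl)-3-methylcyclopentan-1-one | C[Si](C)(c1ccccc1)C[C@@]1(C)CCC(=O)[C@@H]1CO | intermediate
6 | (2S,3S)-3-{[dimethyl(phenyl)silyl]methyl}-3-methyl-2-({[tri(propan-2-yl)silyl]oxy}methyl)cyclopentan-1-one | C[Si](C)(c1ccccc1)C[C@@]1(C)CCC(=O)[C@@H]1CO[Si](C(C)C)(C(C)C)C(C)C | intermediate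
7 | (1R,2S,3S)-3-{[dimethyl(phenyl)silyl]methyl}-3-methyl-1-(propan-2-yl)-2-({[tri(propan-2-yl)silyl]oxy}methyl)cyclopentan-1-ol | C[Si](C)(c1ccccc1)C[C@@]1(C)CC[C@@](O)(C(C)C)[C@@H]1CO[Si](C(C)C)(C(C)C)C(C)C | intermediate
8 | (1R,2S,3S)-3-(hydroxymethyl)-3-methyl-1-(propan-2-yl)-2-({[tri(propan-2-yl)silyl]oxy}methyl)cyclopentan-1-ol | OC[C@@]1(C)CC[C@@](O)(C(C)C)[C@@H]1CO[Si](C(C)C)(C(C)C)C(C)C | intermediate
9 | (1S,2S,3R)-3-hydroxy-1-methyl-3-(propan-2-yl)-2-({[tri(propan-2-yl)silyl]oxy}methyl)cyclopentane-1-carbaldehyde | O=C[C@@]1(C)CC[C@@](O)(C(C)C)[C@@H]1CO[Si](C(C)C)(C(C)C)C(C)C | intermediate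
10 | (1S,2S,3R)-3-hydroxy-2-(hydroxymethyl)-1-methyl-3-(propan-2-yl)cyclopentane-1-carbaldehyde | O=C[C@@]1(C)CC[C@@](O)(C(C)C)[C@@H]1CO | intermediate
11 | 2-(chloromethyl)-3-(trimethylsilyl)prop-1-ene | C=C(CCl)C[Si](C)(C)C | starting material
12 | {2-[(trimethylsilyl)methyl]prop-2-en-1-yl}zinc chloride | C=C(C[Zn]Cl)C[Si](C)(C)C | intermediate
13 | 1-[(1S,2S,3R)-3-hydroxy-2-(hydroxymethyl)-1-methyl-3-(propan-2-yl)cyclopentyl]-3-[(trimethylsilyl)methyl]but-3-en-1-ol (both C5 epimers) | C[Si](C)(C)CC(=C)CC(O)[C@@]1(C)CC[C@@](O)(C(C)C)[C@@H]1CO | intermediate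
14 | (1R,2R,5S)-2-hydroxy-5-methyl-2-(propan-2-yl)-5-{3-[(trimethylsilyl)methyl]but-3-enoyl}cyclopentane-1-carbaldehyde | C[Si](C)(C)CC(=C)CC(=O)[C@@]1(C)CC[C@@](O)(C(C)C)[C@@H]1C=O | intermediate
15 | chloro(methyl)aluminium alkoxide of 14 at the C9 oxygen, aluminium also bound to the C1 aldehyde oxygen (six-membered chelate) | C[Si](C)(C)CC(=C)CC(=O)[C@@]1(C)CC[C@@](O[Al](C)Cl)(C(C)C)[C@@H]1C=O | intermediate
16 | (1R,3aS,8R,8aS)-1,8-dihydroxy-3a-methyl-6-methylidene-1-(propan-2-yl)octahydroazulen-4(1H)-one | O[C@@H]1CC(=C)CC(=O)[C@@]2(C)CC[C@@](O)(C(C)C)[C@H]12 | intermediate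
17 | (1R,3aS,8R,8aS)-1,8-dihydroxy-3a,6-dimethyl-1-(propan-2-yl)-2,3,3a,7,8,8a-hexahydroazulen-4(1H)-one | O[C@@H]1CC(C)=CC(=O)[C@@]2(C)CC[C@@](O)(C(C)C)[C@H]12 | intermediate
18 | vanillic acid (4-hydroxy-3-methoxybenzoic acid) | COc1cc(C(=O)O)ccc1O | starting material
19 | tert-butyldimethylsilyl 4-[(tert-butyldimethylsilyl)oxy]-3-methoxybenzoate | COc1cc(C(=O)O[Si](C)(C)C(C)(C)C)ccc1O[Si](C)(C)C(C)(C)C | intermediate
20 | 4-[(tert-butyldimethylsilyl)oxy]-3-methoxybenzoic acid | COc1cc(C(=O)O)ccc1O[Si](C)(C)C(C)(C)C | intermediate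
21 | (1R,3aS,8R,8aS)-1-hydroxy-3a,6-dimethyl-4-oxo-1-(propan-2-yl)-1,2,3,3a,4,7,8,8a-octahydroazulen-8-yl 4-[(tert-butyldimethylsilyl)oxy]-3-methoxybenzoate | COc1cc(C(=O)O[C@@H]2CC(C)=CC(=O)[C@@]3(C)CC[C@@](O)(C(C)C)[C@H]23)ccc1O[Si](C)(C)C(C)(C)C | intermediate
22 | (1R,3aS,8R,8aS)-1-hydroxy-3a,6-dimethyl-4-oxo-1-(propan-2-yl)-1,2,3,3a,4,7,8,8a-octahydroazulen-8-yl 4-hydroxy-3-methoxybenzoate | COc1cc(C(=O)O[C@@H]2CC(C)=CC(=O)[C@@]3(C)CC[C@@](O)(C(C)C)[C@H]23)ccc1O | target

Total step count: 13. Longest linear sequence: 12 steps (steps 1–10, 12 and 13; step 11 is a one-step side branch).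

Steps most likely to fail

Step 9. The Lewis acid may open the β-hydroxy aldehyde by retro-aldol cleavage or dehydrate it, aluminium may transfer a methyl group to the aldehyde, the allylsilane may be protodesilylated, or facial control at C1 may be insufficient. The fallback reverses the polarity of the closure and sets out from 14. Bromodesilylation with NBS (CH2Cl2, −78 °C; Br+ attacks the alkene terminus and silicon is lost) would give the allylic bromide (1R,2R,5S)-5-[3-(bromomethyl)but-3-enoyl]-2-hydroxy-5-methyl-2-(propan-2-yl)cyclopentane-1-carbaldehyde F1. An intramolecular Nozaki–Hiyama–Kishi-type allylation with CrCl2 (THF, high dilution, rt) would then form the same C1–C2 bond. The allylchromium species is aldehyde-selective, and the chromium alkoxide at C9 can tie the aldehyde oxygen in the same way, so the route would be rejoined at 16.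

Step 1. The catalyst may discriminate the enone faces poorly with the bulky α-silyl Grignard reagent on the five-membered enone, 1,2-addition may compete, or the facial preference of the formaldehyde trapping may be modest. The fallback sets out from 1 and 2 and gives up asymmetric catalysis. Conjugate addition with CuBr·SMe2 and no chiral ligand, followed by the same formaldehyde trapping, would pass through the racemic enolate, that is 4 together with its enantiomer chloromagnesium (3R)-3-{[dimethyl(phenyl)silyl]methyl}-3-methylcyclopent-1-en-1-olate F2. It would deliver the racemic hydroxy ketone, that is 5 together with (2R,3R)-3-{[dimethyl(phenyl)silyl]methyl}-2-(hydroxymethyl)-3-methylcyclopentan-1-one F3. Preparative HPLC on a cellulose tris(3,5-dimethylphenylcarbamate) stationary phase (hexane/2-propanol) would separate the enantiomers, and any C10 epimer in the same run, and the route would be rejoined at 5.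

Step 3. The secondary alkyl reagent may enolise the hindered ketone (with β-elimination of the silyloxy group) or reduce it by β-hydride transfer instead of adding. The fallback sets out from 6 and brings in the three carbons as an sp2 nucleophile. Isopropenylmagnesium bromide with CeCl3 (THF, −78 °C) cannot transfer a β-hydride and is less hindered. With the same facial preference it would give (1S,2S,3S)-3-{[dimethyl(phenyl)silyl]methyl}-3-methyl-1-(prop-1-en-2-yl)-2-({[tri(propan-2-yl)silyl]oxy}methyl)cyclopentan-1-ol F4. Hydrogenation of the 1,1-disubstituted alkene (H2, PtO2, EtOAc, rt) would rejoin the route at 7.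

Further compounds
F1 | step 9 | (1R,2R,5S)-5-[3-(bromomethyl)but-3-enoyl]-2-hydroxy-5-methyl-2-(propan-2-yl)cyclopentane-1-carbaldehyde | BrCC(=C)CC(=O)[C@@]1(C)CC[C@@](O)(C(C)C)[C@@H]1C=O
F2 | step 1 | chloromagnesium (3R)-3-{[dimethyl(phenyl)silyl]methyl}-3-methylcyclopent-1-en-1-olate | C[Si](C)(c1ccccc1)C[C@]1(C)CCC(O[Mg]Cl)=C1
F3 | step 1 | (2R,3R)-3-{[dimethyl(phenyl)silyl]methyl}-2-(hydroxymethyl)-3-methylcyclopentan-1-one | C[Si](C)(c1ccccc1)C[C@]1(C)CCC(=O)[C@H]1CO
F4 | step 3 | (1S,2S,3S)-3-{[dimethyl(phenyl)silyl]methyl}-3-methyl-1-(prop-1-en-2-yl)-2-({[tri(propan-2-yl)silyl]oxy}methyl)cyclopentan-1-ol | C[Si](C)(c1ccccc1)C[C@@]1(C)CC[C@@](O)(C(C)=C)[C@@H]1CO[Si](C(C)C)(C(C)C)C(C)C
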